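## Retrosynthetic overview (carotenoid numbering)

1. The C19 ester (from (E)-dec-2-enoic acid) and the C11=C12 bond are cut last: a Wittig reaction joins a C25 ε-polyenyl phosphonium salt to a C15 lactol, whose opening frees only the C19 hydroxyl for acylation.
2. The key C–C bond is C7–C8: an α-selective carbonyl allylation of 5-oxo-2,5-dihydrofuran-3-carbaldehyde with the allylbarium reagent of the β-ring allylic chloride. The butenolide carries C8–C11 and C19 and locks the C9=C10 geometry.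
3. The C25 piece comes from a C15 ε-ring phosphonium salt and the C10 dialdehyde (Wittig); C6' is set by face-selective hydroboration of an exocyclic diene.
4. No carbocycle is built. Both six-membered rings come from ketoisophorone: the β ring first via (S)-phorenol, the ε ring second via (R)-phorenol, using antipodal transfer-hydrogenation catalysts. The butenolide ring is made once (Wittig then lactonisation) and opened in the final coupling.

Assumption: the transfer hydrogenation of 1 follows the aryl-ketone sense with the alkenyl arm in the aryl role ((S,S)-ligand gives the (S)-alcohol); if the measured rotation shows the opposite, the two catalyst antipodes are exchanged between steps 1 and 10.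

TBS = tert-butyldimethylsilyl throughout.

## Route

**Step 1**
Reactants: 1 ketoisophorone (2,6,6-trimethylcyclohex-2-ene-1,4-dione)
Product: 2 (4S)-4-hydroxy-2,6,6-trimethylcyclohex-2-en-1-one ((S)-phorenol)
Conditions: RuCl(p-cymene)[(S,S)-TsDPEN] (1 mol %), HCO2H/Et3N (5:2), CH2Cl2, 0 °C → rt
Reagents that add atoms: none
Why: Noyori–Ikariya asymmetric transfer hydrogenation reduces only the unhindered C4 carbonyl (C1 is shielded by the quaternary carbon), and the chiral ruthenium hydride sets the carbinol centre as S.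

**Step 2**
Reactants: 2 (S)-phorenol
Product: 3 (4S)-4-(TBS-oxy)-2,6,6-trimethylcyclohex-2-en-1-one
Conditions: TBSCl, imidazole, DMF, rt
Reagents that add atoms: tert-butyldimethylsilyl chloride, CC(C)(C)[Si](C)(C)Cl
Why: Standard silylation of a secondary alcohol; the stereocentre is untouched.

**Step 3**
Reactants: 3 (4S)-4-(TBS-oxy)-2,6,6-trimethylcyclohex-2-en-1-one
Product: 5 (4R)-4-(TBS-oxy)-2,6,6-trimethylcyclohex-1-en-1-yl trifluoromethanesulfonate, via lithium enolate 4 (not isolated)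
Conditions: LiBH(s-Bu)3, THF, −78 °C; then PhNTf2, −78 → 0 °C
Reagents that add atoms: N-phenylbis(trifluoromethanesulfonimide), FC(F)(F)S(=O)(=O)N(c1ccccc1)S(=O)(=O)C(F)(F)F
Why: Conjugate hydride reduction of the β-unsubstituted, carbonyl-hindered enone gives the tetrasubstituted enolate regiospecifically and O-triflation traps it; the carbinol centre is unchanged in space (S becomes R only through the priority change).

**Step 4**
Reactants: 5 vinyl triflate
Product: 6 methyl (4R)-4-(TBS-oxy)-2,6,6-trimethylcyclohex-1-ene-1-carboxylate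
Conditions: Pd(OAc)2 (5 mol %), PPh3 (10 mol %), CO (1 atm), MeOH, Et3N, DMF, 60 °C
Reagents that add atoms: carbon monoxide, [C-]#[O+]; methanol, CO
Why: Palladium-catalysed methoxycarbonylation: zerovalent palladium inserts into the C–OTf bond, CO inserts and methanol cleaves the acyl complex.

**Step 5**
Reactants: 6 methyl ester
Product: 7 [(4R)-4-(TBS-oxy)-2,6,6-trimethylcyclohex-1-en-1-yl]methanol
Conditions: i-Bu2AlH (2.5 equiv), CH2Cl2, −78 → 0 °C
Reagents that add atoms: none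
Why: Hydride reduction of the conjugated ester to the allylic alcohol; the silyl ether and ring alkene are inert.

**Step 6**
Reactants: 7 allylic alcohol
Product: 8 tert-butyl{[(1R)-4-(chloromethyl)-3,5,5-trimethylcyclohex-3-en-1-yl]oxy}dimethylsilane
Conditions: PPh3, CCl4, CH2Cl2, 0 °C → rt
Reagents that add atoms: carbon tetrachloride, ClC(Cl)(Cl)Cl
Why: Appel chlorination under neutral conditions gives the primary allylic chloride (the SN2' position is a hindered tetrasubstituted carbon).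

**Step 7**
Reactants: 9 1,3-dihydroxyacetone (commercial dimer); 10 ethyl (triphenylphosphoranylidene)acetate
Product: 12 4-(hydroxymethyl)furan-2(5H)-one, via hydroxy ester 11 (not isolated)
Conditions: CH2Cl2, rt, 16 h
Reagents that add atoms: none
Why: Wittig olefination of the ketone followed by spontaneous lactonisation of the hydroxymethyl group cis to the ester; the ring thereby fixes the future C19 cis to C11.

**Step 8**
Reactants: 12 4-(hydroxymethyl)furan-2(5H)-one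
Product: 13 5-oxo-2,5-dihydrofuran-3-carbaldehyde
Conditions: Dess–Martin periodinane, CH2Cl2, 0 °C → rt; non-aqueous work-up, used at once
Reagents that add atoms: none
Why: Dess–Martin oxidation of the primary allylic alcohol to the aldehyde without touching the lactone.

**Step 9 (key step)**
Reactants: 8 allylic chloride; 13 5-oxo-2,5-dihydrofuran-3-carbaldehyde
Product: 15 4-{1-hydroxy-2-[(4R)-4-(TBS-oxy)-2,6,6-trimethylcyclohex-1-en-1-yl]ethyl}furan-2(5H)-one (both C8 epimers), via allylbarium chloride 14 (not isolated)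
Conditions: BaI2, lithium biphenylide (LiC12H10, 2 equiv), THF, rt; then 8, −78 °C; then 13, −78 °C
Reagents that add atoms: none
Why: Carbonyl allylation with an allylbarium reagent, which attacks the aldehyde 1,2 through its less substituted (α) carbon and so forms C7–C8 with the ring double bond kept tetrasubstituted. The new C8 carbinol forms unselectively and is erased by the oxidation in step 25.

**Step 10**
Reactants: 1 ketoisophorone
Product: 16 (4R)-4-hydroxy-2,6,6-trimethylcyclohex-2-en-1-one ((R)-phorenol)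
Conditions: RuCl(p-cymene)[(R,R)-TsDPEN] (1 mol %), HCO2H/Et3N (5:2), CH2Cl2, 0 °C → rt
Reagents that add atoms: none
Why: The same asymmetric transfer hydrogenation with the antipodal catalyst sets the future C3' as R.

**Step 11**
Reactants: 16 (R)-phorenol
Product: 17 (4R)-4-(TBS-oxy)-2,6,6-trimethylcyclohex-2-en-1-one
Conditions: TBSCl, imidazole, DMF, rt
Reagents that add atoms: tert-butyldimethylsilyl chloride, CC(C)(C)[Si](C)(C)Cl
Why: Standard silylation; the stereocentre is untouched.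

**Step 12**
Reactants: 17 (4R)-4-(TBS-oxy)-2,6,6-trimethylcyclohex-2-en-1-one
Product: 18 tert-butyldimethyl{[(1R)-3,5,5-trimethyl-4-methylidenecyclohex-2-en-1-yl]oxy}silane
Conditions: Cp2TiMe2 (3 equiv), toluene, 70 °C, dark
Reagents that add atoms: dimethyltitanocene, [CH3-].[CH3-].[Ti+4].c1cc[cH-]c1.c1cc[cH-]c1
Why: Petasis methylenation converts the hindered enone carbonyl into the exocyclic alkene under non-basic conditions, so the γ-stereocentre cannot epimerise.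

**Step 13**
Reactants: 18 exocyclic diene
Product: 20 [(1R,4R)-4-(TBS-oxy)-2,6,6-trimethylcyclohex-2-en-1-yl]methanol, via alkylborane 19 (not isolated)
Conditions: 9-BBN-H, THF, 0 °C → rt; then NaOH, H2O2, 0 °C; chromatography
Reagents that add atoms: hydrogen peroxide, OO
Why: Anti-Markovnikov hydroboration–oxidation of the terminal 1,1-disubstituted alkene only. In the sofa conformer that keeps the silyloxy group pseudo-equatorial, the axial methyl of the neighbouring quaternary carbon blocks one face, so hydrogen is delivered to C6' on the face cis to the silyloxy group and the CH2OH group ends trans (6'R).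

**Step 14**
Reactants: 20 primary alcohol
Product: 21 (1R,4R)-4-(TBS-oxy)-2,6,6-trimethylcyclohex-2-ene-1-carbaldehyde
Conditions: Dess–Martin periodinane, NaHCO3, CH2Cl2, 0 °C
Reagents that add atoms: none
Why: Buffered Dess–Martin oxidation gives the α-branched β,γ-unsaturated aldehyde without epimerisation or conjugation.

**Step 15**
Reactants: 21 aldehyde
Product: 22 (3E)-4-[(1R,4R)-4-(TBS-oxy)-2,6,6-trimethylcyclohex-2-en-1-yl]but-3-en-2-one
Conditions: (MeO)2P(O)CH2C(O)CH3, LiCl, i-Pr2NEt, MeCN, rt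
Reagents that add atoms: dimethyl (2-oxopropyl)phosphonate, CC(=O)CP(=O)(OC)OC
Why: Horner–Wadsworth–Emmons olefination under Masamune–Roush conditions gives the E-enone with a base too weak to epimerise C6'.

**Step 16**
Reactants: 22 enone
Product: 23 ethyl (2E,4E)-3-methyl-5-[(1R,4R)-4-(TBS-oxy)-2,6,6-trimethylcyclohex-2-en-1-yl]penta-2,4-dienoate
Conditions: (EtO)2P(O)CH2CO2Et, NaH, THF, 0 °C → rt
Reagents that add atoms: triethyl phosphonoacetate, CCOC(=O)CP(=O)(OCC)OCC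
Why: Horner–Wadsworth–Emmons olefination of the methyl ketone gives mainly the 2E dienoate; the minor 2Z isomer is removed after step 17.

**Step 17**
Reactants: 23 dienoate
Product: 24 (2E,4E)-3-methyl-5-[(1R,4R)-4-(TBS-oxy)-2,6,6-trimethylcyclohex-2-en-1-yl]penta-2,4-dien-1-ol
Conditions: i-Bu2AlH (2.2 equiv), CH2Cl2, −78 °C; chromatography
Reagents that add atoms: none
Why: 1,2-Reduction of the ester to the allylic alcohol, at which stage the 2E isomer is purified.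

**Step 18**
Reactants: 24 dienol
Product: 26 {(2E,4E)-3-methyl-5-[(1R,4R)-4-(TBS-oxy)-2,6,6-trimethylcyclohex-2-en-1-yl]penta-2,4-dien-1-yl}triphenylphosphonium bromide, via dienyl bromide 25 (not isolated)
Conditions: CBr4, PPh3 (2.5 equiv), CH2Cl2, 0 °C → rt
Reagents that add atoms: triphenylphosphine, c1ccccc1P(c1ccccc1)c1ccccc1; carbon tetrabromide, BrC(Br)(Br)Br
Why: Appel bromination followed by quaternisation with the excess phosphine, under acid-free conditions that keep the allylic silyl ether.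

**Step 19**
Reactants: 26 C15 phosphonium bromide; 27 (2E,4E,6E)-2,7-dimethylocta-2,4,6-trienedial (threefold excess)
Product: 29 (2E,4E,6E,8E,10E,12E)-2,7,11-trimethyl-13-[(1R,4R)-4-(TBS-oxy)-2,6,6-trimethylcyclohex-2-en-1-yl]trideca-2,4,6,8,10,12-hexaenal, via ylide 28 (not isolated)
Conditions: NaOMe, CH2Cl2/MeOH, 0 °C → rt; then heptane, reflux, dark
Reagents that add atoms: none
Why: Mono-Wittig olefination of the symmetrical dialdehyde (the excess suppresses double condensation); heating isomerises the sterically hindered Z isomer of the new double bond to E.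

**Step 20**
Reactants: 29 C25 aldehyde
Product: 30 (2E,4E,6E,8E,10E,12E)-2,7,11-trimethyl-13-[(1R,4R)-4-(TBS-oxy)-2,6,6-trimethylcyclohex-2-en-1-yl]trideca-2,4,6,8,10,12-hexaen-1-ol
Conditions: NaBH4, MeOH/THF, 0 °C
Reagents that add atoms: none
Why: Clean 1,2-reduction of the polyenal to the primary allylic alcohol.

**Step 21**
Reactants: 30 C25 alcohol
Product: 32 {(2E,4E,6E,8E,10E,12E)-2,7,11-trimethyl-13-[(1R,4R)-4-(TBS-oxy)-2,6,6-trimethylcyclohex-2-en-1-yl]trideca-2,4,6,8,10,12-hexaen-1-yl}triphenylphosphonium bromide, via hexaenyl bromide 31 (not isolated)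
Conditions: CBr4, PPh3 (2.5 equiv), CH2Cl2, −20 °C → rt, dark
Reagents that add atoms: triphenylphosphine, c1ccccc1P(c1ccccc1)c1ccccc1; carbon tetrabromide, BrC(Br)(Br)Br
Why: Appel bromination with in-situ quaternisation; the labile polyenyl bromide is trapped at the terminal carbon as the fully conjugated phosphonium salt.

**Step 22**
Reactants: 15 hydroxy butenolide
Product: 33 4-{1-hydroxy-2-[(4R)-4-(TBS-oxy)-2,6,6-trimethylcyclohex-1-en-1-yl]ethyl}-2,5-dihydrofuran-2-ol (stereoisomer mixture)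
Conditions: i-Bu2AlH (2.2 equiv), CH2Cl2, −78 °C; neutral work-up, used crude
Reagents that add atoms: none
Why: Partial reduction of the lactone stops at the lactol (a masked C11 aldehyde) at −78 °C; acid is avoided to prevent dehydration to the furan.

**Step 23**
Reactants: 32 C25 phosphonium bromide; 33 lactol
Product: 35 (3R,3'R,6'R)-3,3'-bis(TBS-oxy)-7,8-dihydro-β,ε-carotene-8,19-diol (all-E polyene; both C8 epimers), via ylide 34 (not isolated)
Conditions: 32 (1.2 equiv), NaN(SiMe3)2, THF, −78 → 0 °C; then 33 pre-treated with NaN(SiMe3)2 (2 equiv), −78 °C → rt; then EtOAc, 65 °C, dark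
Reagents that add atoms: none
Why: Wittig olefination of the ring-opened (Z)-hydroxy enal form of the lactol forms C11=C12 and frees only the C19 hydroxyl. The C9=C10 geometry is inherited from the butenolide, and heating converts the hindered 11Z isomer to 11E.

**Step 24**
Reactants: 35 diol; 36 (2E)-dec-2-enoic acid
Product: 37 (3R,3'R,6'R)-3,3'-bis(TBS-oxy)-8-hydroxy-7,8-dihydro-β,ε-caroten-19-yl (2E)-dec-2-enoate (both C8 epimers)
Conditions: DCC, DMAP (0.1 equiv), CH2Cl2, −20 → 0 °C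
Reagents that add atoms: none
Why: Steglich esterification acylates the primary allylic C19 hydroxyl much faster than the hindered secondary C8 hydroxyl.

**Step 25**
Reactants: 37 hydroxy ester
Product: 38 (3R,3'R,6'R)-3,3'-bis(TBS-oxy)-8-oxo-7,8-dihydro-β,ε-caroten-19-yl (2E)-dec-2-enoate
Conditions: Dess–Martin periodinane, NaHCO3, CH2Cl2, 0 °C → rt
Reagents that add atoms: none
Why: Buffered Dess–Martin oxidation of the only free hydroxyl gives the conjugated C8 ketone and removes the uncontrolled stereocentre.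

**Step 26**
Reactants: 38 bis-silyl ether
Product: 39 (3R,3'R,6'R)-3,3'-dihydroxy-8-oxo-7,8-dihydro-β,ε-caroten-19-yl (2E)-dec-2-enoate (target)
Conditions: HF·pyridine, pyridine, THF, 0 °C → rt, dark
Reagents that add atoms: none
Why: Buffered fluoride desilylation removes both TBS ethers without cleaving the allylic ester or disturbing the polyenone.

## Compound list

1 | ketoisophorone (2,6,6-trimethylcyclohex-2-ene-1,4-dione) | O=C1C(C)=CC(=O)CC1(C)C | starting material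
2 | (4S)-4-hydroxy-2,6,6-trimethylcyclohex-2-en-1-one | O=C1C(C)=C[C@@H](O)CC1(C)C | intermediate
3 | (4S)-4-(TBS-oxy)-2,6,6-trimethylcyclohex-2-en-1-one | O=C1C(C)=C[C@@H](O[Si](C)(C)C(C)(C)C)CC1(C)C | intermediate
4 | lithium (4R)-4-(TBS-oxy)-2,6,6-trimethylcyclohex-1-en-1-olate | [Li]OC1=C(C)C[C@@H](O[Si](C)(C)C(C)(C)C)CC1(C)C | intermediate
5 | (4R)-4-(TBS-oxy)-2,6,6-trimethylcyclohex-1-en-1-yl trifluoromethanesulfonate | FC(F)(F)S(=O)(=O)OC1=C(C)C[C@@H](O[Si](C)(C)C(C)(C)C)CC1(C)C | intermediate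
6 | methyl (4R)-4-(TBS-oxy)-2,6,6-trimethylcyclohex-1-ene-1-carboxylate | COC(=O)C1=C(C)C[C@@H](O[Si](C)(C)C(C)(C)C)CC1(C)C | intermediate
7 | [(4R)-4-(TBS-oxy)-2,6,6-trimethylcyclohex-1-en-1-yl]methanol | OCC1=C(C)C[C@@H](O[Si](C)(C)C(C)(C)C)CC1(C)C | intermediate
8 | tert-butyl{[(1R)-4-(chloromethyl)-3,5,5-trimethylcyclohex-3-en-1-yl]oxy}dimethylsilane | ClCC1=C(C)C[C@@H](O[Si](C)(C)C(C)(C)C)CC1(C)C | intermediate
9 | 1,3-dihydroxyacetone (commercial dimer) | OCC(=O)CO | starting material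
10 | ethyl (triphenylphosphoranylidene)acetate | CCOC(=O)C=P(c1ccccc1)(c1ccccc1)c1ccccc1 | starting material
11 | ethyl 4-hydroxy-3-(hydroxymethyl)but-2-enoate | CCOC(=O)C=C(CO)CO | intermediate
12 | 4-(hydroxymethyl)furan-2(5H)-one | O=C1OCC(CO)=C1 | intermediate
13 | 5-oxo-2,5-dihydrofuran-3-carbaldehyde | O=CC1=CC(=O)OC1 | intermediate
14 | {[(4R)-4-(TBS-oxy)-2,6,6-trimethylcyclohex-1-en-1-yl]methyl}barium chloride | Cl[Ba]CC1=C(C)C[C@@H](O[Si](C)(C)C(C)(C)C)CC1(C)C | intermediate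
15 | 4-{1-hydroxy-2-[(4R)-4-(TBS-oxy)-2,6,6-trimethylcyclohex-1-en-1-yl]ethyl}furan-2(5H)-one, both carbinol (C8) epimers | O=C1OCC(C(O)CC2=C(C)C[C@@H](O[Si](C)(C)C(C)(C)C)CC2(C)C)=C1 | intermediate
16 | (4R)-4-hydroxy-2,6,6-trimethylcyclohex-2-en-1-one | O=C1C(C)=C[C@H](O)CC1(C)C | intermediate
17 | (4R)-4-(TBS-oxy)-2,6,6-trimethylcyclohex-2-en-1-one | O=C1C(C)=C[C@H](O[Si](C)(C)C(C)(C)C)CC1(C)C | intermediate
18 | tert-butyldimethyl{[(1R)-3,5,5-trimethyl-4-methylidenecyclohex-2-en-1-yl]oxy}silane | C=C1C(C)=C[C@H](O[Si](C)(C)C(C)(C)C)CC1(C)C | intermediate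
19 | 9-{[(1R,4R)-4-(TBS-oxy)-2,6,6-trimethylcyclohex-2-en-1-yl]methyl}-9-borabicyclo[3.3.1]nonane | C(B1C2CCCC1CCC2)[C@H]1C(C)=C[C@H](O[Si](C)(C)C(C)(C)C)CC1(C)C | intermediate
20 | [(1R,4R)-4-(TBS-oxy)-2,6,6-trimethylcyclohex-2-en-1-yl]methanol (trans) | OC[C@H]1C(C)=C[C@H](O[Si](C)(C)C(C)(C)C)CC1(C)C | intermediate
21 | (1R,4R)-4-(TBS-oxy)-2,6,6-trimethylcyclohex-2-ene-1-carbaldehyde | O=C[C@H]1C(C)=C[C@H](O[Si](C)(C)C(C)(C)C)CC1(C)C | intermediate
22 | (3E)-4-[(1R,4R)-4-(TBS-oxy)-2,6,6-trimethylcyclohex-2-en-1-yl]but-3-en-2-one | CC(=O)/C=C/[C@H]1C(C)=C[C@H](O[Si](C)(C)C(C)(C)C)CC1(C)C | intermediate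
23 | ethyl (2E,4E)-3-methyl-5-[(1R,4R)-4-(TBS-oxy)-2,6,6-trimethylcyclohex-2-en-1-yl]penta-2,4-dienoate | CCOC(=O)/C=C(C)/C=C/[C@H]1C(C)=C[C@H](O[Si](C)(C)C(C)(C)C)CC1(C)C | intermediate
24 | (2E,4E)-3-methyl-5-[(1R,4R)-4-(TBS-oxy)-2,6,6-trimethylcyclohex-2-en-1-yl]penta-2,4-dien-1-ol | OC/C=C(C)/C=C/[C@H]1C(C)=C[C@H](O[Si](C)(C)C(C)(C)C)CC1(C)C | intermediate
25 | (2E,4E)-1-bromo-3-methyl-5-[(1R,4R)-4-(TBS-oxy)-2,6,6-trimethylcyclohex-2-en-1-yl]penta-2,4-diene | BrC/C=C(C)/C=C/[C@H]1C(C)=C[C@H](O[Si](C)(C)C(C)(C)C)CC1(C)C | intermediate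
26 | {(2E,4E)-3-methyl-5-[(1R,4R)-4-(TBS-oxy)-2,6,6-trimethylcyclohex-2-en-1-yl]penta-2,4-dien-1-yl}triphenylphosphonium bromide | c1ccccc1[P+](c1ccccc1)(c1ccccc1)C/C=C(C)/C=C/[C@H]1C(C)=C[C@H](O[Si](C)(C)C(C)(C)C)CC1(C)C.[Br-] | intermediate
27 | (2E,4E,6E)-2,7-dimethylocta-2,4,6-trienedial (C10 dialdehyde) | O=C/C(C)=C/C=C/C=C(C)/C=O | starting material
28 | ylide of 26, {(2E,4E)-3-methyl-5-[(1R,4R)-4-(TBS-oxy)-2,6,6-trimethylcyclohex-2-en-1-yl]penta-2,4-dien-1-ylidene}triphenylphosphorane | c1ccccc1P(c1ccccc1)(c1ccccc1)=C/C=C(C)/C=C/[C@H]1C(C)=C[C@H](O[Si](C)(C)C(C)(C)C)CC1(C)C | intermediate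
29 | (2E,4E,6E,8E,10E,12E)-2,7,11-trimethyl-13-[(1R,4R)-4-(TBS-oxy)-2,6,6-trimethylcyclohex-2-en-1-yl]trideca-2,4,6,8,10,12-hexaenal (C25 aldehyde) | O=C/C(C)=C/C=C/C=C(C)/C=C/C=C(C)/C=C/[C@H]1C(C)=C[C@H](O[Si](C)(C)C(C)(C)C)CC1(C)C | intermediate
30 | (2E,4E,6E,8E,10E,12E)-2,7,11-trimethyl-13-[(1R,4R)-4-(TBS-oxy)-2,6,6-trimethylcyclohex-2-en-1-yl]trideca-2,4,6,8,10,12-hexaen-1-ol | OC/C(C)=C/C=C/C=C(C)/C=C/C=C(C)/C=C/[C@H]1C(C)=C[C@H](O[Si](C)(C)C(C)(C)C)CC1(C)C | intermediate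
31 | the corresponding all-E 1-bromo-hexaene (C25 bromide) | BrC/C(C)=C/C=C/C=C(C)/C=C/C=C(C)/C=C/[C@H]1C(C)=C[C@H](O[Si](C)(C)C(C)(C)C)CC1(C)C | intermediate
32 | {(2E,4E,6E,8E,10E,12E)-2,7,11-trimethyl-13-[(1R,4R)-4-(TBS-oxy)-2,6,6-trimethylcyclohex-2-en-1-yl]trideca-2,4,6,8,10,12-hexaen-1-yl}triphenylphosphonium bromide | c1ccccc1[P+](c1ccccc1)(c1ccccc1)C/C(C)=C/C=C/C=C(C)/C=C/C=C(C)/C=C/[C@H]1C(C)=C[C@H](O[Si](C)(C)C(C)(C)C)CC1(C)C.[Br-] | intermediate
33 | 4-{1-hydroxy-2-[(4R)-4-(TBS-oxy)-2,6,6-trimethylcyclohex-1-en-1-yl]ethyl}-2,5-dihydrofuran-2-ol, mixture of lactol and carbinol epimers | OC1OCC(C(O)CC2=C(C)C[C@@H](O[Si](C)(C)C(C)(C)C)CC2(C)C)=C1 | intermediate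
34 | ylide of 32 (all-E hexaenylidene triphenylphosphorane) | c1ccccc1P(c1ccccc1)(c1ccccc1)=C/C(C)=C/C=C/C=C(C)/C=C/C=C(C)/C=C/[C@H]1C(C)=C[C@H](O[Si](C)(C)C(C)(C)C)CC1(C)C | intermediate
35 | (3R,3'R,6'R)-3,3'-bis(TBS-oxy)-7,8-dihydro-β,ε-carotene-8,19-diol, all-E polyene with C19 cis to C11, both C8 epimers | OC\C(=C/C=C/C(C)=C/C=C/C=C(C)/C=C/C=C(C)/C=C/[C@H]1C(C)=C[C@H](O[Si](C)(C)C(C)(C)C)CC1(C)C)C(O)CC1=C(C)C[C@@H](O[Si](C)(C)C(C)(C)C)CC1(C)C | intermediate
36 | (2E)-dec-2-enoic acid | CCCCCCC/C=C/C(=O)O | starting material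
37 | (3R,3'R,6'R)-3,3'-bis(TBS-oxy)-8-hydroxy-7,8-dihydro-β,ε-caroten-19-yl (2E)-dec-2-enoate, both C8 epimers | CCCCCCC/C=C/C(=O)OC\C(=C/C=C/C(C)=C/C=C/C=C(C)/C=C/C=C(C)/C=C/[C@H]1C(C)=C[C@H](O[Si](C)(C)C(C)(C)C)CC1(C)C)C(O)CC1=C(C)C[C@@H](O[Si](C)(C)C(C)(C)C)CC1(C)C | intermediate
38 | (3R,3'R,6'R)-3,3'-bis(TBS-oxy)-8-oxo-7,8-dihydro-β,ε-caroten-19-yl (2E)-dec-2-enoate | CCCCCCC/C=C/C(=O)OC\C(=C/C=C/C(C)=C/C=C/C=C(C)/C=C/C=C(C)/C=C/[C@H]1C(C)=C[C@H](O[Si](C)(C)C(C)(C)C)CC1(C)C)C(=O)CC1=C(C)C[C@@H](O[Si](C)(C)C(C)(C)C)CC1(C)C | intermediate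
39 | (3R,3'R,6'R)-3,3'-dihydroxy-8-oxo-7,8-dihydro-β,ε-caroten-19-yl (2E)-dec-2-enoate (CNP0332433.1) | CCCCCCC/C=C/C(=O)OC\C(=C/C=C/C(C)=C/C=C/C=C(C)/C=C/C=C(C)/C=C/[C@H]1C(C)=C[C@H](O)CC1(C)C)C(=O)CC1=C(C)C[C@@H](O)CC1(C)C | target

## Totals and risks

Total steps: 26. Longest linear sequence: 16 steps (steps 10–21, then 23–26, from ketoisophorone through the ε-ring branch).

**Step 9 (α-selective allylbarium addition to the sensitive formyl butenolide).** The fallback sets out from 3 and returns at 15. Hydrogenation of the enone double bond (H2, Pd/C, EtOAc) gives (4R)-4-(TBS-oxy)-2,2,6-trimethylcyclohexanone F1 (C6 epimers, of no consequence). Wittig methylenation (Ph3PCH3Br, KOt-Bu, toluene, 90 °C) gives tert-butyldimethyl{[(1R)-3,3,5-trimethyl-4-methylidenecyclohexyl]oxy}silane F2. A Me2AlCl-promoted carbonyl-ene reaction of F2 with aldehyde 13 (CH2Cl2, −78 → −20 °C) then forms C7–C8. The only allylic hydrogen is the ring C–H next to the methyl group, so the double bond lands in the tetrasubstituted ring position and 15 results with no α/γ question.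

**Step 13 (facial selectivity of the hydroboration that sets C6').** If the borane adds mainly to the other face, the fallback uses the enantiomeric ring and corrects C3' afterwards; it sets out from 3 and returns at 20.
- Petasis methylenation of 3 gives tert-butyldimethyl{[(1S)-3,5,5-trimethyl-4-methylidenecyclohex-2-en-1-yl]oxy}silane F3.
- Hydroboration–oxidation (9-BBN-H; NaOH, H2O2) then gives the cis alcohol [(1R,4S)-4-(TBS-oxy)-2,6,6-trimethylcyclohex-2-en-1-yl]methanol F4, which already has the correct C6'.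
- Pivaloylation (PivCl, pyridine) gives [(1R,4S)-4-(TBS-oxy)-2,6,6-trimethylcyclohex-2-en-1-yl]methyl pivalate F5.
- Desilylation (Bu4NF, THF) gives [(1R,4S)-4-hydroxy-2,6,6-trimethylcyclohex-2-en-1-yl]methyl pivalate F6.
- Mitsunobu inversion (4-nitrobenzoic acid, PPh3, DIAD) gives (1R,4R)-3,5,5-trimethyl-4-[(pivaloyloxy)methyl]cyclohex-2-en-1-yl 4-nitrobenzoate F7.
- Selective methanolysis (K2CO3, MeOH, 0 °C) gives [(1R,4R)-4-hydroxy-2,6,6-trimethylcyclohex-2-en-1-yl]methyl pivalate F8.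
- Silylation (TBSCl, imidazole) gives [(1R,4R)-4-(TBS-oxy)-2,6,6-trimethylcyclohex-2-en-1-yl]methyl pivalate F9, and i-Bu2AlH removes the pivalate to give 20.

**Step 23 (Wittig reaction on the dehydration-prone lactol with two free hydroxyls).** The fallback opens the lactone as an amide instead; it sets out from 15 and returns at 37.
- Silylation (Et3SiCl, imidazole) gives 4-{1-(triethylsilyloxy)-2-[(4R)-4-(TBS-oxy)-2,6,6-trimethylcyclohex-1-en-1-yl]ethyl}furan-2(5H)-one F10.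
- Aminolysis (MeNHOMe·HCl, AlMe3, CH2Cl2) gives (2E)-3-(hydroxymethyl)-N-methoxy-N-methyl-4-(triethylsilyloxy)-5-[(4R)-4-(TBS-oxy)-2,6,6-trimethylcyclohex-1-en-1-yl]pent-2-enamide F11.
- Esterification with 36 (DCC, DMAP) gives the corresponding C19 (2E)-dec-2-enoate Weinreb amide F12.
- Cp2Zr(H)Cl reduces the amide, not the esters, to the enal (2E)-2-{1-(triethylsilyloxy)-2-[(4R)-4-(TBS-oxy)-2,6,6-trimethylcyclohex-1-en-1-yl]ethyl}-4-oxobut-2-en-1-yl (2E)-dec-2-enoate F13.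
- Wittig reaction with ylide 34, now with no free alkoxide present, gives (3R,3'R,6'R)-3,3'-bis(TBS-oxy)-8-(triethylsilyloxy)-7,8-dihydro-β,ε-caroten-19-yl (2E)-dec-2-enoate F14.
- Selective removal of the triethylsilyl group (HF·pyridine, pyridine, THF, 0 °C) gives 37.

## Further compounds

F1 | step 9 | (4R)-4-(TBS-oxy)-2,2,6-trimethylcyclohexanone (C6 epimers) | O=C1C(C)C[C@@H](O[Si](C)(C)C(C)(C)C)CC1(C)C
F2 | step 9 | tert-butyldimethyl{[(1R)-3,3,5-trimethyl-4-methylidenecyclohexyl]oxy}silane (C5 epimers) | C=C1C(C)C[C@@H](O[Si](C)(C)C(C)(C)C)CC1(C)C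
F3 | step 13 | tert-butyldimethyl{[(1S)-3,5,5-trimethyl-4-methylidenecyclohex-2-en-1-yl]oxy}silane | C=C1C(C)=C[C@@H](O[Si](C)(C)C(C)(C)C)CC1(C)C
F4 | step 13 | [(1R,4S)-4-(TBS-oxy)-2,6,6-trimethylcyclohex-2-en-1-yl]methanol (cis) | OC[C@H]1C(C)=C[C@@H](O[Si](C)(C)C(C)(C)C)CC1(C)C
F5 | step 13 | [(1R,4S)-4-(TBS-oxy)-2,6,6-trimethylcyclohex-2-en-1-yl]methyl pivalate | CC(C)(C)C(=O)OC[C@H]1C(C)=C[C@@H](O[Si](C)(C)C(C)(C)C)CC1(C)C
F6 | step 13 | [(1R,4S)-4-hydroxy-2,6,6-trimethylcyclohex-2-en-1-yl]methyl pivalate | CC(C)(C)C(=O)OC[C@H]1C(C)=C[C@@H](O)CC1(C)C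
F7 | step 13 | (1R,4R)-3,5,5-trimethyl-4-[(pivaloyloxy)methyl]cyclohex-2-en-1-yl 4-nitrobenzoate | CC(C)(C)C(=O)OC[C@H]1C(C)=C[C@H](OC(=O)c2ccc(cc2)[N+](=O)[O-])CC1(C)C
F8 | step 13 | [(1R,4R)-4-hydroxy-2,6,6-trimethylcyclohex-2-en-1-yl]methyl pivalate | CC(C)(C)C(=O)OC[C@H]1C(C)=C[C@H](O)CC1(C)C
F9 | step 13 | [(1R,4R)-4-(TBS-oxy)-2,6,6-trimethylcyclohex-2-en-1-yl]methyl pivalate | CC(C)(C)C(=O)OC[C@H]1C(C)=C[C@H](O[Si](C)(C)C(C)(C)C)CC1(C)C
F10 | step 23 | 4-{1-(triethylsilyloxy)-2-[(4R)-4-(TBS-oxy)-2,6,6-trimethylcyclohex-1-en-1-yl]ethyl}furan-2(5H)-one (both C8 epimers) | O=C1OCC(C(O[Si](CC)(CC)CC)CC2=C(C)C[C@@H](O[Si](C)(C)C(C)(C)C)CC2(C)C)=C1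
F11 | step 23 | (2E)-3-(hydroxymethyl)-N-methoxy-N-methyl-4-(triethylsilyloxy)-5-[(4R)-4-(TBS-oxy)-2,6,6-trimethylcyclohex-1-en-1-yl]pent-2-enamide | CON(C)C(=O)/C=C(\CO)C(O[Si](CC)(CC)CC)CC1=C(C)C[C@@H](O[Si](C)(C)C(C)(C)C)CC1(C)C
F12 | step 23 | (2E)-dec-2-enoate ester of F11 at its hydroxymethyl group | CCCCCCC/C=C/C(=O)OC\C(=C/C(=O)N(C)OC)C(O[Si](CC)(CC)CC)CC1=C(C)C[C@@H](O[Si](C)(C)C(C)(C)C)CC1(C)C
F13 | step 23 | (2E)-2-{1-(triethylsilyloxy)-2-[(4R)-4-(TBS-oxy)-2,6,6-trimethylcyclohex-1-en-1-yl]ethyl}-4-oxobut-2-en-1-yl (2E)-dec-2-enoate | CCCCCCC/C=C/C(=O)OC\C(=C/C=O)C(O[Si](CC)(CC)CC)CC1=C(C)C[C@@H](O[Si](C)(C)C(C)(C)C)CC1(C)C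
F14 | step 23 | (3R,3'R,6'R)-3,3'-bis(TBS-oxy)-8-(triethylsilyloxy)-7,8-dihydro-β,ε-caroten-19-yl (2E)-dec-2-enoate | CCCCCCC/C=C/C(=O)OC\C(=C/C=C/C(C)=C/C=C/C=C(C)/C=C/C=C(C)/C=C/[C@H]1C(C)=C[C@H](O[Si](C)(C)C(C)(C)C)CC1(C)C)C(O[Si](CC)(CC)CC)CC1=C(C)C[C@@H](O[Si](C)(C)C(C)(C)C)CC1(C)C
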